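**Retrosynthetic overview** (A = 1,4-phenylene ring; B = catechol ring; C = 1,3-phenylene ring; D = phenol ring carrying the ortho aryloxy group)
1. The target comes from its tri-O-methyl ether by global BBr3 demethylation.
2. Key disconnection: the 18-membered ring is opened at the A–O–D diaryl ether, not at an ethano bridge. It is closed by an intramolecular Ullmann macro-etherification (A-ring OH onto the D-ring C–Br ortho to OMe).
3. Both ArCH2–CH2Ar bridges are cut at the aryl–CH2 (sp2–sp3) bond. Each is made by styrene hydroboration/B-alkyl Suzuki coupling with ArI over ArBr selection, so the bridges arrive saturated, with no olefination and no hydrogenation.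
4. The hindered B–O–C ether is made by SNAr on 2-fluoro-3,4-dimethoxybenzaldehyde. The CHO activates the fluoride and then becomes the vinyl group.
5. All four benzene rings are purchased. They are joined in the order C–D, then B, then A. The macrocycle is the only ring formed, and it is formed last.

Assumption: the SMILES contains no stereocentre and the macrocycle is conformationally mobile, with no isolable planar or axial chirality. The target is therefore achiral, and "single enantiomer" needs no stereocontrol.

**Step 1**
Reactants: 1, 3-vinylphenol; 2, 2-bromo-4-iodoanisole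
Product: 3, 3-[2-(3-bromo-4-methoxyphenyl)ethyl]phenol
Conditions: (i) 9-BBN (2.2 equiv), THF, 0 °C to rt; (ii) H2O quench, then 2 (0.95 equiv), PdCl2(dppf) (3 mol %), aq K3PO4, THF/DMF, rt; NH4Cl work-up
Reagents that add atoms: none beyond the reactants (2, COc1ccc(I)cc1Br, supplies the aryl unit; 9-BBN leaves only H)
Why: Hydroboration/B-alkyl Suzuki–Miyaura coupling, in which 9-BBN adds anti-Markovnikov to the styrene (one equivalent is consumed as the hydrolysable ArO–BBN borinate) and Pd(0)/dppf at rt inserts into C–I far faster than into the hindered, electron-rich ortho-methoxy C–Br, giving the saturated C–D bridge directly with no stereocentre formed.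

**Step 2**
Reactants: 3; 4, 2-fluoro-3,4-dimethoxybenzaldehyde
Product: 5, 2-{3-[2-(3-bromo-4-methoxyphenyl)ethyl]phenoxy}-3,4-dimethoxybenzaldehyde
Conditions: K2CO3, DMAc, 130 °C, N2
Reagents that add atoms: none beyond the reactants (4, COc1ccc(C=O)c(F)c1OC)
Why: SNAr (addition–elimination), in which the ortho-formyl group stabilises the Meisenheimer adduct and fluoride is the only viable leaving group, while the unactivated D-ring C–Br is inert to phenoxide and carbonate without a metal.

**Step 3**
Reactants: 5; 6, methyltriphenylphosphonium bromide
Product: 7, 2-{3-[2-(3-bromo-4-methoxyphenyl)ethyl]phenoxy}-3,4-dimethoxystyrene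
Conditions: 6, KOtBu, THF, 0 °C to rt
Reagents that add atoms: methyltriphenylphosphonium bromide, C[P+](c1ccccc1)(c1ccccc1)c1ccccc1.[Br-] (adds CH2)
Why: Wittig methylenation of a non-enolisable aryl aldehyde, with the aryl bromide and all aryl ethers inert to the ylide.

**Step 4**
Reactants: 7; 8, 4-iodophenol
Product: 9, 4-[2-(2-{3-[2-(3-bromo-4-methoxyphenyl)ethyl]phenoxy}-3,4-dimethoxyphenyl)ethyl]phenol
Conditions: (i) 9-BBN (1.5 equiv), THF, rt to 40 °C; (ii) H2O quench, then 8 (1.3 equiv), PdCl2(dppf) (5 mol %), AsPh3, Cs2CO3, DMF/THF/H2O, rt to 35 °C
Reagents that add atoms: none beyond the reactants (8, Oc1ccc(I)cc1)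
Why: Second hydroboration/B-alkyl Suzuki–Miyaura coupling, in which intermolecular coupling with the aryl iodide at or below 35 °C outruns both oxidative addition into the ortho-methoxy aryl bromide and the strained 13-membered intramolecular alternative, so ring A with its free OH and the saturated A–B bridge are installed in one operation.

**Step 5 (key step)**
Reactants: 9
Product: 10, marchantin H tri-O-methyl ether (18-membered macrocycle)
Conditions: CuBr·SMe2 (2 equiv), Cs2CO3 (3 equiv), pyridine, 115 °C, Ar, syringe-pump addition to about 3 mM
Reagents that add atoms: none (loss of HBr)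
Why: Intramolecular Ullmann diaryl-ether condensation, in which the Cu(I) phenoxide of ring A reacts at the only C–Br bond (the ortho-OMe assists Cu binding), high dilution favours the nearly unstrained 18-membered ring, and the same 4-alkylphenol/3-bromo-4-methoxyaryl pairing is known to close more strained 15-membered diaryl-ether cyclophanes.

**Step 6**
Reactants: 10
Product: 11, marchantin H
Conditions: BBr3 (9 equiv), CH2Cl2, −78 °C to rt; degassed ice-water work-up
Reagents that add atoms: none (three CH3 groups are replaced by H)
Why: Lewis-acid aryl methyl ether cleavage, in which BBr3 cleaves only the O–CH3 bonds while the diaryl ethers and bibenzyl bridges are inert and there is no stereochemistry to disturb.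

**Compound list**
1 | 3-vinylphenol | C=Cc1cccc(O)c1 | starting material
2 | 2-bromo-4-iodoanisole | COc1ccc(I)cc1Br | starting material
3 | 3-[2-(3-bromo-4-methoxyphenyl)ethyl]phenol | COc1ccc(CCc2cccc(O)c2)cc1Br | intermediate
4 | 2-fluoro-3,4-dimethoxybenzaldehyde | COc1ccc(C=O)c(F)c1OC | starting material
5 | 2-{3-[2-(3-bromo-4-methoxyphenyl)ethyl]phenoxy}-3,4-dimethoxybenzaldehyde | COc1ccc(CCc2cccc(Oc3c(C=O)ccc(OC)c3OC)c2)cc1Br | intermediate
6 | methyltriphenylphosphonium bromide | C[P+](c1ccccc1)(c1ccccc1)c1ccccc1.[Br-] | starting material (reagent)
7 | 2-{3-[2-(3-bromo-4-methoxyphenyl)ethyl]phenoxy}-3,4-dimethoxystyrene | COc1ccc(CCc2cccc(Oc3c(C=C)ccc(OC)c3OC)c2)cc1Br | intermediate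
8 | 4-iodophenol | Oc1ccc(I)cc1 | starting material
9 | seco bromo-phenol, 4-[2-(2-{3-[2-(3-bromo-4-methoxyphenyl)ethyl]phenoxy}-3,4-dimethoxyphenyl)ethyl]phenol | COc1ccc(CCc2cccc(Oc3c(CCc4ccc(O)cc4)ccc(OC)c3OC)c2)cc1Br | intermediate
10 | marchantin H tri-O-methyl ether | COc1ccc2cc1Oc1ccc(cc1)CCc1ccc(OC)c(OC)c1Oc1cccc(c1)CC2 | intermediate
11 | marchantin H (achiral) | Oc1ccc2cc1Oc1ccc(cc1)CCc1ccc(O)c(O)c1Oc1cccc(c1)CC2 | target

**Total step count:** 6
**Longest linear sequence:** 6 (1 → 3 → 5 → 7 → 9 → 10 → 11)

**Steps most likely to fail, with fallbacks**
1. **Step 5, macro-Ullmann.** The risks are oligomerisation and hydrodebromination. Fallback: move the ring-closing bond.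
   - Make the A–O–D ether first, intermolecularly, by Chan–Lam coupling of 5-iodo-2-methoxyphenol with 4-bromophenylboronic acid.
   - Run the same sequence: B-alkyl Suzuki of hydroborated 1 at the D-ring C–I, SNAr with 4, then methylenation.
   - Close the ring by intramolecular hydroboration/B-alkyl Suzuki coupling of the B-ring styrene onto the A-ring C–Br. The step count is unchanged.
2. **Step 4, I/Br-selective Suzuki coupling with a free iodophenol.** The risks are loss of the D-ring Br and sluggish coupling of the iodophenoxide. Fallback: abandon cross-coupling for this bridge.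
   - Olefinate aldehyde 5 with the ylide from 4-(TBSO)benzyltriphenylphosphonium bromide.
   - Reduce the stilbene with diimide (TsNHNH2/NaOAc), which spares ArBr.
   - Remove the silyl group with TBAF to reach 9.
3. **Step 2, SNAr on a hindered fluoride.** The para-OMe weakens the activating power of the CHO. Fallback: change the electrophile and the mechanism. Use an ortho-carbonyl-assisted Ullmann coupling of 3 with 2-bromo-3,4-dimethoxybenzaldehyde (Cu, K2CO3, pyridine). The chelating, CHO-activated C–Br should react in preference to the D-ring C–Br.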